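**Plan**

- Retrosynthesis: after the resolving esters are removed, the two cyclobutane bonds are cut first (the CH on the enol-ether β-carbon to CMe2, and the ring-fusion CH to the CH next to CMe2). Then come the pyran O–C(Me) bond and the C=C between the oxepinone CH2 carbon and the aldehyde carbon of citral, leaving a 2-prenyl-3,7-dioxygenated dibenzo[b,f]oxepin-10(11H)-one and citral.
- Enabling feature: the cyclobutane shares one edge with a pyran whose O–C=C unit is the enol ether of the oxepinone, and the quaternary O–C(Me) carbon of that pyran carries the CH2CH2 link to the opposite cyclobutane edge. The cage is therefore the internal [2+2] adduct of the C3=C4 bond of a 2-methyl-2-(4-methylpent-3-enyl)-2H-pyran with its own Me2C=CH end (a 1,6-diene), and that pyran is the 6π valence isomer of the citral alkylidene ketone.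
- Forward: an Ullmann ether joins ring A to ring B and a Friedel–Crafts acylation closes the oxepinone; iodination, demethylation, silylation and Stille prenylation follow. One flask then closes the pyran (oxa-6π), the cyclopentane and, last, the cyclobutane ([2+2]).
- Stereochemistry: the quaternary carbon forms racemic, because its 2H-pyran precursor is stereolabile through ring opening. The three CH stereocentres follow from it by ring-fusion geometry. The absolute configuration comes from resolution as bis-(1S)-camphanates, followed by ester cleavage.

Key step: step 7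

Remark: commercial citral is used as its E/Z mixture, since both isomers converge on the same alkylidene ketone and 2H-pyran.

**Route**

Step 1
Reactants: 1 2-(2-bromo-4-methoxyphenyl)acetic acid; 2 3-methoxyphenol
Product: 3 2-[4-methoxy-2-(3-methoxyphenoxy)phenyl]acetic acid
Conditions: CuI (10 mol%), N,N-dimethylglycine (30 mol%), Cs2CO3 (3 equiv), 1,4-dioxane, 100 °C; aq. HCl work-up
Reagents that add atoms: none
Why: Copper-catalysed Ullmann diaryl ether synthesis, accelerated by the amino-acid ligand and the ortho-carboxymethyl group, is the standard entry to 2-aryloxyphenylacetic acids and forms no stereocentre.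

Step 2
Reactants: 3 2-[4-methoxy-2-(3-methoxyphenoxy)phenyl]acetic acid
Product: 4 3,7-dimethoxydibenzo[b,f]oxepin-10(11H)-one
Conditions: P2O5/MeSO3H (1:10 w/w), 40 °C
Reagents that add atoms: none
Why: Intramolecular Friedel–Crafts acylation closes the seven-membered ring at the carbon of ring B that is para to OMe and ortho to the ether oxygen, the only doubly activated site the tethered acylium ion can reach.

Step 3
Reactants: 4 3,7-dimethoxydibenzo[b,f]oxepin-10(11H)-one
Product: 5 2-iodo-3,7-dimethoxydibenzo[b,f]oxepin-10(11H)-one
Conditions: N-iodosuccinimide (1.05 equiv), CF3CO2H (10 mol%), MeCN, 0 °C to rt, dark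
Reagents that add atoms: N-iodosuccinimide, O=C1CCC(=O)N1I
Why: Electrophilic aromatic iodination should go to C2 of ring A (ortho to OMe, para to the ring oxygen), because both oxygens of ring B are tied up in push–pull conjugation with the ketone and C4 is flanked by two substituents.

Step 4
Reactants: 5 2-iodo-3,7-dimethoxydibenzo[b,f]oxepin-10(11H)-one
Product: 6 3,7-dihydroxy-2-iododibenzo[b,f]oxepin-10(11H)-one
Conditions: BBr3 (5 equiv), CH2Cl2, −78 °C to rt; then H2O
Reagents that add atoms: none
Why: Lewis-acid cleavage of aryl methyl ethers (BBr3 demethylation) is placed here, before any acid-sensitive alkene or enol ether exists, and leaves the diaryl ether, ketone and aryl iodide intact.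

Step 5
Reactants: 6 3,7-dihydroxy-2-iododibenzo[b,f]oxepin-10(11H)-one
Product: 7 2-iodo-3,7-bis(triisopropylsilyloxy)dibenzo[b,f]oxepin-10(11H)-one
Conditions: i-Pr3SiCl (2.5 equiv), imidazole (5 equiv), DMF, rt to 40 °C
Reagents that add atoms: triisopropylsilyl chloride, CC(C)[Si](Cl)(C(C)C)C(C)C
Why: Silylation of both phenols as robust triisopropylsilyl ethers masks phenol acidity and the nucleophilic arene positions for the condensation, and allows a final fluoride unmasking that spares the enol ether and the prenyl group.

Step 6
Reactants: 7 2-iodo-3,7-bis(triisopropylsilyloxy)dibenzo[b,f]oxepin-10(11H)-one; 8 tributyl(3-methylbut-2-en-1-yl)stannane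
Product: 9 2-(3-methylbut-2-en-1-yl)-3,7-bis(triisopropylsilyloxy)dibenzo[b,f]oxepin-10(11H)-one
Conditions: Pd(PPh3)4 (5 mol%), DMF, 90 °C, degassed
Reagents that add atoms: none
Why: Stille cross-coupling of an aryl iodide with the prenylstannane runs under neutral conditions that tolerate the enolisable ketone and should deliver the linear prenyl arene, as is established for prenylation of oxygenated aryl halides.

Step 7
Reactants: 9 2-(3-methylbut-2-en-1-yl)-3,7-bis(triisopropylsilyloxy)dibenzo[b,f]oxepin-10(11H)-one; 10 citral (3,7-dimethylocta-2,6-dienal, E/Z mixture)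
Product: 13 racemic bis(triisopropylsilyl) ether of the target, via dienone 11 (not isolated), via 2H-pyran 12 (not isolated)
Conditions: citral (2 equiv), piperidine (30 mol%), AcOH (30 mol%), 4 Å MS, toluene, 80 °C; then dilute to 0.01 M, 9-fluorenone (20 mol%), Ar, 405 nm LEDs, 15 °C
Reagents that add atoms: none
Why: Piperidinium acetate turns citral into its iminium ion, the enol of the only enolisable CH2 of 9 (C11, activated by the aryl ketone and ring A) adds 1,2 because the β,β-disubstitution of citral blocks 1,4-addition, and loss of the amine gives 1-oxatriene 11, whose thermal disrotatory oxa-6π electrocyclisation closes the pyran by O–C bond formation (Knoevenagel/oxa-6π sequence, the formal oxa-[3+3] annulation known for citral with activated carbonyl compounds). Triplet energy transfer from 9-fluorenone to the aryl-conjugated dienyl ether of 12 then triggers the intramolecular [2+2] photocycloaddition of the pyran C3=C4 bond with the Me2C=CH terminus, the reaction type by which 2-methyl-2-homoprenyl-2H-chromenes give cyclol skeletons. The cyclopentane closes first by 5-exo attack of pyran C3 on the CH terminus (rule of five), and the cyclobutane closes last by combination of the resulting tertiary radical with the allylic radical at pyran C4 after intersystem crossing. The quaternary O-bearing carbon forms without facial bias and stays labile through 11, so 13 is racemic, but the three new CH stereocentres are dictated by it, because the CH2CH2 link can only span a cis-fused bicyclo[3.2.0]heptane and the cyclobutane can only be cis-fused to the pyran. The step needs the cycloaddition to run through 12 and not 11, which the substrate secures because only 12 holds a rigid s-cis diene that cannot relax by E/Z isomerisation, while photoisomerised 11 re-enters the equilibrium and is drained through 12. It also needs the product to be a photochemical sink, so a low-energy sensitiser is chosen that should excite the dienyl-stilbene chromophore of 12 but not the less conjugated enol-ether stilbene of 13 or the isolated trisubstituted alkenes.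

Step 8
Reactants: 13 racemic bis(triisopropylsilyl) ether of the target
Product: 15 bis-(1S)-camphanate of the target, via racemic diol 14 (not isolated)
Conditions: Bu4NF (2.5 equiv), THF, 0 °C; then (1S)-(−)-camphanic chloride (4 equiv), Et3N (4 equiv), DMAP (20 mol%), 0 °C to rt; diastereomers separated by silica chromatography and crystallisation
Reagents that add atoms: (1S,4R)-camphanic chloride, O=C(Cl)[C@@]12CC[C@@](C)(C(=O)O1)C2(C)C
Why: Fluoride desilylation followed in the same flask by DMAP-catalysed acylation of the phenoxides with an enantiopure acid chloride is a classical resolution through covalent diastereomers, and the auxiliary of known configuration lets the target-configured isomer be assigned by X-ray crystallography.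

Step 9
Reactants: 15 bis-(1S)-camphanate of the target
Product: 16 target compound CNP0185814.1
Conditions: K2CO3 (3 equiv), MeOH/THF, 0 °C to rt; aq. NH4Cl
Reagents that add atoms: none
Why: Mild base-mediated transesterification of the two aryl esters releases the phenols without touching the enol ether, the prenyl group or any stereocentre.

**Compound list**

1 | 2-(2-bromo-4-methoxyphenyl)acetic acid | COc1ccc(CC(=O)O)c(Br)c1 | starting material
2 | 3-methoxyphenol | COc1cccc(O)c1 | starting material
3 | 2-[4-methoxy-2-(3-methoxyphenoxy)phenyl]acetic acid | COc1cccc(Oc2cc(OC)ccc2CC(=O)O)c1 | intermediate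
4 | 3,7-dimethoxydibenzo[b,f]oxepin-10(11H)-one | COc1ccc2CC(=O)c3ccc(OC)cc3Oc2c1 | intermediate
5 | 2-iodo-3,7-dimethoxydibenzo[b,f]oxepin-10(11H)-one | COc1cc2Oc3cc(OC)ccc3C(=O)Cc2cc1I | intermediate
6 | 3,7-dihydroxy-2-iododibenzo[b,f]oxepin-10(11H)-one | Oc1cc2Oc3cc(O)ccc3C(=O)Cc2cc1I | intermediate
7 | 2-iodo-3,7-bis(triisopropylsilyloxy)dibenzo[b,f]oxepin-10(11H)-one | CC(C)[Si](Oc1cc2Oc3cc(O[Si](C(C)C)(C(C)C)C(C)C)ccc3C(=O)Cc2cc1I)(C(C)C)C(C)C | intermediate
8 | tributyl(3-methylbut-2-en-1-yl)stannane | CCCC[Sn](CCCC)(CCCC)CC=C(C)C | starting material
9 | 2-(3-methylbut-2-en-1-yl)-3,7-bis(triisopropylsilyloxy)dibenzo[b,f]oxepin-10(11H)-one | CC(C)=CCc1cc2CC(=O)c3ccc(O[Si](C(C)C)(C(C)C)C(C)C)cc3Oc2cc1O[Si](C(C)C)(C(C)C)C(C)C | intermediate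
10 | citral (3,7-dimethylocta-2,6-dienal, E/Z mixture) | CC(C)=CCCC(C)=CC=O | starting material
11 | dienone: 11-(3,7-dimethylocta-2,6-dien-1-ylidene) derivative of 9 (1-oxatriene, alkene isomers interconverting) | CC(C)=CCCC(C)=CC=C1C(=O)c2ccc(O[Si](C(C)C)(C(C)C)C(C)C)cc2Oc2cc(O[Si](C(C)C)(C(C)C)C(C)C)c(CC=C(C)C)cc12 | intermediate
12 | 2H-pyran: 2-methyl-2-(4-methylpent-3-enyl)-2H-pyran fused through its O–C=C unit to C10–C11 of the 2-prenyl-3,7-bis(triisopropylsilyloxy)dibenzo[b,f]oxepine (racemic, stereolabile) | CC(C)=CCCC1(C)C=CC2=C(O1)c1ccc(O[Si](C(C)C)(C(C)C)C(C)C)cc1Oc1cc(O[Si](C(C)C)(C(C)C)C(C)C)c(CC=C(C)C)cc12 | intermediate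
13 | bis(triisopropylsilyl) ether of the target ring system, all-cis cage, racemate (the enantiomer leading to the target is drawn) | CC(C)=CCc1cc2c(cc1O[Si](C(C)C)(C(C)C)C(C)C)Oc1cc(O[Si](C(C)C)(C(C)C)C(C)C)ccc1C1=C2[C@@H]2[C@H]3[C@H](CC[C@@]3(C)O1)C2(C)C | intermediate
14 | racemic diol (racemic form of the target; the target enantiomer is drawn) | CC(C)=CCc1cc2c(cc1O)Oc1cc(O)ccc1C1=C2[C@@H]2[C@H]3[C@H](CC[C@@]3(C)O1)C2(C)C | intermediate
15 | bis-(1S,4R)-camphanate of the target; core: quaternary O–C(Me) R, ring-fusion CH R, CH on the enol-ether β-carbon R, CH next to CMe2 S | CC(C)=CCc1cc2c(cc1OC(=O)[C@@]56CC[C@@](C)(C(=O)O5)C6(C)C)Oc1cc(OC(=O)[C@@]78CC[C@@](C)(C(=O)O7)C8(C)C)ccc1C1=C2[C@@H]2[C@H]3[C@H](CC[C@@]3(C)O1)C2(C)C | intermediate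
16 | target CNP0185814.1: 2-prenyl-3,7-dihydroxydibenzo[b,f]oxepine carrying the fused pyran/cyclobutane/cyclopentane cage on C10–C11; quaternary O–C(Me) R, ring-fusion CH R, CH on the enol-ether β-carbon R, CH next to CMe2 S | CC(C)=CCc1cc2c(cc1O)Oc1cc(O)ccc1C1=C2[C@@H]2[C@H]3[C@H](CC[C@@]3(C)O1)C2(C)C | target

**Step count and risks**

Total step count: 9. Longest linear sequence: 9 steps (from 1).

Steps most likely to fail:

1. Step 7. The condensation of a singly activated ketone may be slow and lose out to self-condensation of citral. The pyran–dienone equilibrium may lie on the dienone side and starve the cycloaddition. The cyclobutane may revert on re-excitation. The fallback sets out from 9 and returns at 13. Compound 9 is deprotonated with LiN(SiMe3)2 in THF at −78 °C and treated with citral to give the β-hydroxy ketone F1 (directed aldol addition). MsCl and excess Et3N in CH2Cl2 at 0 °C convert it into the methanesulfonate F2, which eliminates in the same flask to the equilibrating pair 11/12. This is filtered and irradiated in degassed acetone (solvent as triplet sensitiser, borosilicate glass, 350 nm lamps), the classical conditions for chromene-to-cyclol photocycloaddition, to give 13.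

2. Step 6. Oxidative addition into the hindered, electron-rich aryl iodide may be slow. Allylic transposition during transmetalation would give coupling at the tertiary carbon. Protodeiodination may compete. The fallback sets out from 7 and returns at 9. Stille coupling of 7 with allyltributylstannane (Pd(PPh3)4, toluene, 100 °C), which has no regiochemical ambiguity, gives the allyl arene F3. Olefin cross-metathesis with excess 2-methylbut-2-ene ((H2IMes)(PCy3)Cl2Ru=CHPh, the second-generation Grubbs catalyst, CH2Cl2, 40 °C) then converts the allyl group into the prenyl group of 9.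

3. Step 8. The two diastereomeric bis-esters may fail to separate because the auxiliaries are remote from the cage. Acylation of the hindered phenol next to the prenyl group may be incomplete. The fallback sets out from 13 and returns at 16. The enantiomers of 13 are separated without derivatisation by preparative chromatography on a chiral stationary phase (amylose carbamate phase, supercritical CO2/alcohol) to give the single-enantiomer silyl ether F4, whose configuration is assigned by comparison of chiroptical data with the natural product. Bu4NF in THF at 0 °C then removes both silyl groups to give 16.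

**Further compounds**

F1 | step 7 | β-hydroxy ketone, aldol adduct of 9 with citral (diastereomer mixture) | CC(C)=CCCC(C)=CC(O)C1C(=O)c2ccc(O[Si](C(C)C)(C(C)C)C(C)C)cc2Oc2cc(O[Si](C(C)C)(C(C)C)C(C)C)c(CC=C(C)C)cc12
F2 | step 7 | methanesulfonate of F1 | CC(C)=CCCC(C)=CC(OS(C)(=O)=O)C1C(=O)c2ccc(O[Si](C(C)C)(C(C)C)C(C)C)cc2Oc2cc(O[Si](C(C)C)(C(C)C)C(C)C)c(CC=C(C)C)cc12
F3 | step 6 | 2-allyl-3,7-bis(triisopropylsilyloxy)dibenzo[b,f]oxepin-10(11H)-one | C=CCc1cc2CC(=O)c3ccc(O[Si](C(C)C)(C(C)C)C(C)C)cc3Oc2cc1O[Si](C(C)C)(C(C)C)C(C)C
F4 | step 8 | single enantiomer of 13 with the configuration of the target | CC(C)=CCc1cc2c(cc1O[Si](C(C)C)(C(C)C)C(C)C)Oc1cc(O[Si](C(C)C)(C(C)C)C(C)C)ccc1C1=C2[C@@H]2[C@H]3[C@H](CC[C@@]3(C)O1)C2(C)C
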